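The route rests on cutting the C2=C3 double bond of the 5-hydroxyindole. C3 carries the hexasubstituted central benzene ring and C2 is a bare CH. C3 therefore maps onto a diaryl ketone carbon and C2 onto a formamide carbon, held ortho to each other at C3a and C7a of the benzo ring. Low-valent titanium joins these two carbonyl carbons and removes both oxygens, closing the pyrrole ring in one operation without a second hindered biaryl coupling. The precursor is an N-(2-aroylphenyl)formamide whose aroyl group already bears the four methoxy groups and the 6-methoxyindol-3-yl unit. The phenol and that indole nitrogen carry triisopropylsilyl groups, removed together at the end.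

Key step: step 7

Assumption: the two aryl–indolyl axes are taken to rotate freely at room temperature, so the target and all intermediates are treated as single compounds without axial stereoisomers.
Abbreviations: TIPS = triisopropylsilyl; NBS = N-bromosuccinimide; EDC = 1-ethyl-3-[3-(dimethylamino)propyl]carbodiimide; HOBt = 1-hydroxybenzotriazole; TBAF = tetrabutylammonium fluoride.

Step 1
Reactants: 1 6-methoxy-1H-indole
Product: 4 3-bromo-6-methoxy-1-(triisopropylsilyl)-1H-indole, via lithium 6-methoxyindol-1-ide 2 (not isolated), via 6-methoxy-1-(triisopropylsilyl)-1H-indole 3 (not isolated)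
Conditions: n-BuLi (1.05 equiv), THF, −78 to −10 °C; TIPSCl (1.1 equiv), −78 to 0 °C; NBS (1.0 equiv), −78 °C to rt, dark
Reagents that add atoms: triisopropylsilyl chloride, CC(C)[Si](Cl)(C(C)C)C(C)C; N-bromosuccinimide, O=C1CCC(=O)N1Br
Why: N-lithiation and silylation followed in the same flask by electrophilic bromination with NBS is the standard one-pot entry to 3-bromo-1-silylindoles, C3 being the enamine-like and most nucleophilic carbon; the bulky, oxygen-free silyl group is chosen because it screens C2–H and C7–H from butyllithium in step 6, offers titanium no Lewis-basic handle in step 7 and leaves with fluoride in step 8.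

Step 2
Reactants: 5 1,2,4,5-tetramethoxybenzene; 4 3-bromo-6-methoxy-1-(triisopropylsilyl)-1H-indole
Product: 8 6-methoxy-3-(2,3,5,6-tetramethoxyphenyl)-1-(triisopropylsilyl)-1H-indole, via 2,3,5,6-tetramethoxyphenyllithium 6 (not isolated), via (2,3,5,6-tetramethoxyphenyl)zinc chloride 7 (not isolated)
Conditions: 5 (1.5 equiv), n-BuLi (1.45 equiv), THF, 0 °C to rt; ZnCl2 (1.6 equiv), 0 °C to rt; 4 (1.0 equiv), Pd2(dba)3 (2 mol %), RuPhos (8 mol %), THF, 65 °C
Reagents that add atoms: none
Why: Directed ortho-metalation of 5 at a C–H flanked by two methoxy groups, transmetalation to zinc and Negishi coupling under zerovalent palladium with a bulky biarylphosphine, a combination suited to di-ortho-substituted arylzinc reagents, should give the monoarylated ring without statistical desymmetrisation, and the anhydrous, base-free medium spares the N–Si bond.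

Step 3
Reactants: 9 2-amino-5-hydroxybenzoic acid
Product: 10 2-amino-5-hydroxy-N-methoxy-N-methylbenzamide
Conditions: MeNHOMe·HCl, EDC·HCl, HOBt, iPr2NEt, degassed DMF, argon, 0 °C to rt
Reagents that add atoms: N,O-dimethylhydroxylamine hydrochloride, CNOC.Cl
Why: Carbodiimide/HOBt amide coupling works on unprotected anthranilic acids because the hydrogen-bonded, conjugated aniline is a far poorer nucleophile than N,O-dimethylhydroxylamine, any phenol ester formed in passing is aminolysed back, and exclusion of air protects the para-aminophenol unit from oxidation.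

Step 4
Reactants: 10 2-amino-5-hydroxy-N-methoxy-N-methylbenzamide
Product: 11 2-amino-N-methoxy-N-methyl-5-[(triisopropylsilyl)oxy]benzamide
Conditions: TIPSCl (1.1 equiv), imidazole (2.5 equiv), DMF, 0 °C to rt
Reagents that add atoms: triisopropylsilyl chloride, CC(C)[Si](Cl)(C(C)C)C(C)C
Why: Imidazole-promoted silylation is selective for the phenol, since an N–Si bond on the deactivated aniline would not survive aqueous work-up, and it ends the oxidation sensitivity of the aminophenol.

Step 5
Reactants: 11 2-amino-N-methoxy-N-methyl-5-[(triisopropylsilyl)oxy]benzamide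
Product: 12 2-formamido-N-methoxy-N-methyl-5-[(triisopropylsilyl)oxy]benzamide
Conditions: HCO2H, Ac2O, 55 °C, then 11, THF, 0 °C to rt
Reagents that add atoms: formic acid, O=CO (delivered as acetic formic anhydride, CC(=O)OC=O)
Why: N-formylation with the mixed anhydride transfers the more electrophilic formyl group even to ortho-acyl anilines, under conditions too mild to touch the aryl silyl ether or the Weinreb amide.

Step 6
Reactants: 8 6-methoxy-3-(2,3,5,6-tetramethoxyphenyl)-1-(triisopropylsilyl)-1H-indole; 12 2-formamido-N-methoxy-N-methyl-5-[(triisopropylsilyl)oxy]benzamide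
Product: 16 N-{2-[2,3,5,6-tetramethoxy-4-(6-methoxy-1-(triisopropylsilyl)-1H-indol-3-yl)benzoyl]-4-[(triisopropylsilyl)oxy]phenyl}formamide, via 4-indolyl-2,3,5,6-tetramethoxyphenyllithium 13 (not isolated), via sodium formamidate 14 (not isolated), via tetrahedral lithium sodium adduct 15 (not isolated)
Conditions: 8, n-BuLi (1.1 equiv), TMEDA (1.1 equiv), THF, 0 °C; separately 12 (1.3 equiv), NaH (1.35 equiv), THF, 0 °C; combine at −78 °C, warm to −20 °C; AcOH, THF, −78 °C
Reagents that add atoms: none
Why: Directed ortho-metalation removes the only C–H of 8 that lies between two methoxy groups (indole C2–H and C7–H are screened by the silyl group), and the aryllithium acylates the Weinreb amide (Weinreb ketone synthesis) while the formamide, pre-converted with NaH into its unreactive sodium salt, neither quenches nor captures the nucleophile; the chelated adduct 15 prevents over-addition and the cold AcOH quench releases ketone and formamide together, so no nitro group, oxidation or reduction is needed on the way to 16.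

Step 7
Reactants: 16 N-{2-[2,3,5,6-tetramethoxy-4-(6-methoxy-1-(triisopropylsilyl)-1H-indol-3-yl)benzoyl]-4-[(triisopropylsilyl)oxy]phenyl}formamide
Product: 17 3-{2,3,5,6-tetramethoxy-4-[6-methoxy-1-(triisopropylsilyl)-1H-indol-3-yl]phenyl}-5-[(triisopropylsilyl)oxy]-1H-indole
Conditions: TiCl3 (4 equiv), Zn dust (8 equiv), DME, reflux, 2 h; then 16 in DME added slowly, reflux; filtration through silica
Reagents that add atoms: none
Why: Low-valent titanium made from TiCl3 and zinc transfers electrons to the diaryl ketone of 16, the more easily reduced carbonyl, to give a titanium-bound ketyl or dianion at the future C3. This carbon attacks the formamide carbonyl carbon (future C2) on the neighbouring ring position in a 5-exo-trig closure to a titanium-bridged indoline-2,3-diolate, and transfer of both oxygens to the oxophilic metal then leaves the aromatic C2=C3 bond. The closest known reaction type is the Fürstner indole synthesis, the intramolecular McMurry-type oxo-amide coupling of 2-acylanilides, in which a formamide supplies an unsubstituted C2. No stereocentre is formed. The step needs keto–amide cross-coupling in preference to intermolecular pinacol or olefin formation and to plain reduction of the ketone; the ortho placement lets one titanium centre bind both carbonyls, and the two methoxy groups flanking the ketone block its dimerisation. The aryl methyl ethers, the aryl silyl ether and the N-silylindole offer no reducible or strongly chelating site, and loss of the N-silyl group to adventitious HCl would be harmless because step 8 removes it anyway.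

Step 8
Reactants: 17 3-{2,3,5,6-tetramethoxy-4-[6-methoxy-1-(triisopropylsilyl)-1H-indol-3-yl]phenyl}-5-[(triisopropylsilyl)oxy]-1H-indole
Product: 18 3-[2,3,5,6-tetramethoxy-4-(6-methoxy-1H-indol-3-yl)phenyl]-1H-indol-5-ol
Conditions: TBAF (2.5 equiv), AcOH (2.5 equiv), THF, argon, 0 °C to rt
Reagents that add atoms: none
Why: Fluoride-induced desilylation cleaves the O–Si and the N–Si bond in the same operation, the acetic acid buffer keeps the air-sensitive 5-hydroxyindole from standing as its phenoxide, and nothing else in 17 responds to fluoride.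

Compound list
1 | 6-methoxy-1H-indole | COc1ccc2cc[nH]c2c1 | starting material
2 | lithium 6-methoxyindol-1-ide | COc1ccc2cc[n-]c2c1.[Li+] | intermediate
3 | 6-methoxy-1-(triisopropylsilyl)-1H-indole | COc1ccc2ccn([Si](C(C)C)(C(C)C)C(C)C)c2c1 | intermediate
4 | 3-bromo-6-methoxy-1-(triisopropylsilyl)-1H-indole | COc1ccc2c(Br)cn([Si](C(C)C)(C(C)C)C(C)C)c2c1 | intermediate
5 | 1,2,4,5-tetramethoxybenzene | COc1cc(OC)c(OC)cc1OC | starting material
6 | 2,3,5,6-tetramethoxyphenyllithium | [Li]c1c(OC)c(OC)cc(OC)c1OC | intermediate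
7 | (2,3,5,6-tetramethoxyphenyl)zinc chloride | Cl[Zn]c1c(OC)c(OC)cc(OC)c1OC | intermediate
8 | 6-methoxy-3-(2,3,5,6-tetramethoxyphenyl)-1-(triisopropylsilyl)-1H-indole | COc1ccc2c(-c3c(OC)c(OC)cc(OC)c3OC)cn([Si](C(C)C)(C(C)C)C(C)C)c2c1 | intermediate
9 | 2-amino-5-hydroxybenzoic acid | Nc1ccc(O)cc1C(=O)O | starting material
10 | 2-amino-5-hydroxy-N-methoxy-N-methylbenzamide | CON(C)C(=O)c1cc(O)ccc1N | intermediate
11 | 2-amino-N-methoxy-N-methyl-5-[(triisopropylsilyl)oxy]benzamide | CON(C)C(=O)c1cc(O[Si](C(C)C)(C(C)C)C(C)C)ccc1N | intermediate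
12 | 2-formamido-N-methoxy-N-methyl-5-[(triisopropylsilyl)oxy]benzamide | CON(C)C(=O)c1cc(O[Si](C(C)C)(C(C)C)C(C)C)ccc1NC=O | intermediate
13 | {2,3,5,6-tetramethoxy-4-[6-methoxy-1-(triisopropylsilyl)-1H-indol-3-yl]phenyl}lithium | [Li]c1c(OC)c(OC)c(-c2cn([Si](C(C)C)(C(C)C)C(C)C)c3cc(OC)ccc23)c(OC)c1OC | intermediate
14 | sodium salt of 12 (N-deprotonated formamide) | CON(C)C(=O)c1cc(O[Si](C(C)C)(C(C)C)C(C)C)ccc1[N-]C=O.[Na+] | intermediate
15 | tetrahedral adduct of 13 and 14 (lithium alkoxide, sodium formamidate, racemic at the new carbon) | COc1ccc2c(-c3c(OC)c(OC)c(C([O-])(N(C)OC)c4cc(O[Si](C(C)C)(C(C)C)C(C)C)ccc4[N-]C=O)c(OC)c3OC)cn([Si](C(C)C)(C(C)C)C(C)C)c2c1.[Li+].[Na+] | intermediate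
16 | N-{2-[2,3,5,6-tetramethoxy-4-(6-methoxy-1-(triisopropylsilyl)-1H-indol-3-yl)benzoyl]-4-[(triisopropylsilyl)oxy]phenyl}formamide | COc1ccc2c(-c3c(OC)c(OC)c(C(=O)c4cc(O[Si](C(C)C)(C(C)C)C(C)C)ccc4NC=O)c(OC)c3OC)cn([Si](C(C)C)(C(C)C)C(C)C)c2c1 | intermediate
17 | 3-{2,3,5,6-tetramethoxy-4-[6-methoxy-1-(triisopropylsilyl)-1H-indol-3-yl]phenyl}-5-[(triisopropylsilyl)oxy]-1H-indole | COc1ccc2c(-c3c(OC)c(OC)c(-c4c[nH]c5ccc(O[Si](C(C)C)(C(C)C)C(C)C)cc45)c(OC)c3OC)cn([Si](C(C)C)(C(C)C)C(C)C)c2c1 | intermediate
18 | 3-[2,3,5,6-tetramethoxy-4-(6-methoxy-1H-indol-3-yl)phenyl]-1H-indol-5-ol | COc1ccc2c(-c3c(OC)c(OC)c(-c4c[nH]c5ccc(O)cc45)c(OC)c3OC)c[nH]c2c1 | target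

Total step count: 8
Longest linear sequence: 6 steps (steps 3, 4, 5, 6, 7, 8); the indole branch (steps 1, 2, 6, 7, 8) counts 5.

Steps most likely to fail

1. Step 7.
- Risk: the twisted ketone between two methoxy groups may undergo plain reduction without C–C bond formation, or deoxygenation of the titanium-bound diolate may stall.
- Fallback: the pyrrole ring construction is replaced by a direct biaryl coupling. It sets out from 8 and returns at 18.
- Commercial 5-hydroxyindole is bis-silylated (NaH, TIPSCl, THF/DMF) to 1-(triisopropylsilyl)-5-[(triisopropylsilyl)oxy]-1H-indole F1.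
- Bromination with NBS (THF, −78 °C) gives 3-bromo-1-(triisopropylsilyl)-5-[(triisopropylsilyl)oxy]-1H-indole F2.
- Compound 8 is lithiated to 13 as in step 6 and treated with ZnCl2 to give {2,3,5,6-tetramethoxy-4-[6-methoxy-1-(triisopropylsilyl)-1H-indol-3-yl]phenyl}zinc chloride F3.
- Negishi coupling of the two partners under the conditions validated in step 2 gives 3-{2,3,5,6-tetramethoxy-4-[6-methoxy-1-(triisopropylsilyl)-1H-indol-3-yl]phenyl}-1-(triisopropylsilyl)-5-[(triisopropylsilyl)oxy]-1H-indole F4.
- TBAF/AcOH as in step 8 then leads to 18.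

2. Step 6.
- Risk: addition of the hindered aryllithium to the ortho-substituted Weinreb amide may be slow, so that proton transfer or base-induced loss of formaldehyde from the N-methoxy group competes.
- Fallback: the electrophile becomes a small, more reactive aldehyde, at the cost of one oxidation. It sets out from 12 and 8 and returns at 16.
- Compound 12 is reduced with DIBAL-H (2.2 equiv, THF, −78 °C; the first equivalent deprotonates and so shields the formamide) to N-{2-formyl-4-[(triisopropylsilyl)oxy]phenyl}formamide F5.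
- NaH in THF converts this into sodium formyl{2-formyl-4-[(triisopropylsilyl)oxy]phenyl}azanide F6.
- Addition of 13 at −78 °C gives racemic N-{2-[hydroxy(2,3,5,6-tetramethoxy-4-(6-methoxy-1-(triisopropylsilyl)-1H-indol-3-yl)phenyl)methyl]-4-[(triisopropylsilyl)oxy]phenyl}formamide F7.
- Oxidation with Dess–Martin periodinane (NaHCO3, CH2Cl2) gives 16.

3. Step 2.
- Risk: transmetalation and reductive elimination at the hindered centre may be sluggish, with hydrodebromination of the bromoindole or homocoupling taking over.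
- Fallback: the polarity of the coupling is reversed and zinc is replaced by boron. It sets out from 3 and 6 and returns at 8.
- Compound 3, isolated by leaving NBS out of step 1, undergoes iridium-catalysed C–H borylation ([Ir(OMe)(cod)]2, dtbpy, B2pin2, hexane, 60 °C). The silyl group steers this to C3, giving 6-methoxy-3-(4,4,5,5-tetramethyl-1,3,2-dioxaborolan-2-yl)-1-(triisopropylsilyl)-1H-indole F8.
- Compound 6 is quenched with iodine at −78 °C to give 3-iodo-1,2,4,5-tetramethoxybenzene F9.
- Suzuki–Miyaura coupling (Pd(OAc)2, SPhos, K3PO4, toluene/water, 90 °C) joins the two to 8.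

Further compounds
F1 | step 7 | 1-(triisopropylsilyl)-5-[(triisopropylsilyl)oxy]-1H-indole | CC(C)[Si](Oc1ccc2c(ccn2[Si](C(C)C)(C(C)C)C(C)C)c1)(C(C)C)C(C)C
F2 | step 7 | 3-bromo-1-(triisopropylsilyl)-5-[(triisopropylsilyl)oxy]-1H-indole | CC(C)[Si](Oc1ccc2c(c1)c(Br)cn2[Si](C(C)C)(C(C)C)C(C)C)(C(C)C)C(C)C
F3 | step 7 | {2,3,5,6-tetramethoxy-4-[6-methoxy-1-(triisopropylsilyl)-1H-indol-3-yl]phenyl}zinc chloride | Cl[Zn]c1c(OC)c(OC)c(-c2cn([Si](C(C)C)(C(C)C)C(C)C)c3cc(OC)ccc23)c(OC)c1OC
F4 | step 7 | 3-{2,3,5,6-tetramethoxy-4-[6-methoxy-1-(triisopropylsilyl)-1H-indol-3-yl]phenyl}-1-(triisopropylsilyl)-5-[(triisopropylsilyl)oxy]-1H-indole | COc1ccc2c(-c3c(OC)c(OC)c(-c4cn([Si](C(C)C)(C(C)C)C(C)C)c5ccc(O[Si](C(C)C)(C(C)C)C(C)C)cc45)c(OC)c3OC)cn([Si](C(C)C)(C(C)C)C(C)C)c2c1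
F5 | step 6 | N-{2-formyl-4-[(triisopropylsilyl)oxy]phenyl}formamide | O=CNc1ccc(O[Si](C(C)C)(C(C)C)C(C)C)cc1C=O
F6 | step 6 | sodium formyl{2-formyl-4-[(triisopropylsilyl)oxy]phenyl}azanide | O=C[N-]c1ccc(O[Si](C(C)C)(C(C)C)C(C)C)cc1C=O.[Na+]
F7 | step 6 | racemic N-{2-[hydroxy(2,3,5,6-tetramethoxy-4-(6-methoxy-1-(triisopropylsilyl)-1H-indol-3-yl)phenyl)methyl]-4-[(triisopropylsilyl)oxy]phenyl}formamide | COc1ccc2c(-c3c(OC)c(OC)c(C(O)c4cc(O[Si](C(C)C)(C(C)C)C(C)C)ccc4NC=O)c(OC)c3OC)cn([Si](C(C)C)(C(C)C)C(C)C)c2c1
F8 | step 2 | 6-methoxy-3-(4,4,5,5-tetramethyl-1,3,2-dioxaborolan-2-yl)-1-(triisopropylsilyl)-1H-indole | COc1ccc2c(B3OC(C)(C)C(C)(C)O3)cn([Si](C(C)C)(C(C)C)C(C)C)c2c1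
F9 | step 2 | 3-iodo-1,2,4,5-tetramethoxybenzene | COc1cc(OC)c(OC)c(I)c1OC
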